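**Plan**

Retrosynthesis: the pyrrolidine-2,4-dione ring (N1, C2, C3, C4, C5) is opened first at C3–C4, the Claisen bond between the acetyl-bearing carbon and the former leucine carboxyl carbon, and with it at N1–C2, which removes a four-carbon acetylketene unit; then the exocyclic N-acyl amide bond is cut, and last the C2'=C3' double bond of the C12 chain.
Forward: a Doebner condensation builds the E-enoic acid from a C10 aldehyde, amide coupling attaches it to a D-leucine ester, and the secondary amide is joined with diketene through its lithium amidate so that the ring closes in the same flask and gives the target directly, with no protecting group and no step after ring closure.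
Enabling feature: C3 lies between the C2 lactam carbonyl and the exocyclic acetyl carbonyl, so it is a stabilised 1,3-dicarbonyl carbanion held 1,5 to the ester carbon that becomes C4. The finished C2/acetyl/C4 tricarbonyl array is acidic enough to take up the expelled methoxide, which drives the closure; the same Claisen bond between an amino acid carboxyl carbon and a malonyl-derived carbon is the one by which 3-acyltetramic acids are assembled in nature.
Stereochemistry: C5 (R) is bought as D-leucine and is never the most acidic position of any intermediate; the E double bond is set in the Doebner step.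

Key step: step 3

Remark: the target is treated as the C4-enol tautomer drawn in its SMILES; the tautomers of a 3-acyltetramic acid equilibrate freely and are one compound.

**Route**

Step 1
Reactants: 1 decanal; 2 malonic acid
Product: 4 (2E)-dodec-2-enoic acid, via decylidenemalonic acid 3 (not isolated)
Conditions: pyridine, piperidine (cat.), rt then 95 °C
Reagents that add atoms: none
Why: Doebner modification of the Knoevenagel condensation: the aldehyde condenses with malonic acid to the alkylidenemalonic acid 3, which loses CO2 in hot pyridine to the conjugated acid, the E geometry being the thermodynamically preferred outcome because the nonyl chain ends up trans to the carboxyl group.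

Step 2
Reactants: 4 (2E)-dodec-2-enoic acid; 5 D-leucine methyl ester hydrochloride
Product: 8 methyl (2R)-2-[(2E)-dodec-2-enoylamino]-4-methylpentanoate, via O-acylisourea 6 (not isolated), via benzotriazolyl ester 7 (not isolated)
Conditions: EDC·HCl, HOBt, N-methylmorpholine, CH2Cl2, 0 °C to rt
Reagents that add atoms: none
Why: Carbodiimide amide coupling through the HOBt active ester: the free primary amine should acylate much faster than it adds to the β-carbon of the enoate, and the stereocenter lies on the amine partner, which has no path to an oxazolone here, so the R configuration should be carried through unchanged.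

Step 3
Reactants: 8 methyl (2R)-2-[(2E)-dodec-2-enoylamino]-4-methylpentanoate; 9 diketene
Product: 13 reutericyclin C, via lithium amidate 10 (not isolated), via imide lithium enolate 11 (not isolated), via lithium tetramate 12 (not isolated)
Conditions: LiN(SiMe3)2 (1.05 equiv), THF, −78 °C; diketene (1.1 equiv), −78 °C to rt; then 1 M HCl, 0 °C
Reagents that add atoms: none
Why: Proposed new method: the lithium amidate 10 should open diketene at the lactone carbonyl to give the β-keto imide enolate 11, whose C3 carbanion attacks the leucine ester carbonyl and expels methoxide, which is taken up at once by the strongly acidic tricarbonyl product, so that one equivalent of base carries the whole cascade to the tetramate salt 12. The closest known reaction types are the N-acetoacetylation of lactam and oxazolidinone anions by diketene and the Lacey–Dieckmann cyclization of N-acetoacetyl α-amino esters; what is new is their fusion on an acyclic secondary N-enoyl amide. The pyrrolidine-2,4-dione ring closes in a 5-(enolexo)-exo-trig Claisen mode through the acetyl enolate, which the C3 acetyl group of the target makes possible. No new stereocenter arises; C5 comes from D-leucine and should keep its configuration because the negative charge always rests on a more acidic site (the N–H, then the 1,3-dicarbonyl C–H, then the tricarbonyl enol) and no excess base remains. The step needs N- over O-acylation of the amidate and 5-exo attack on the ester over 6-endo conjugate addition to the enoyl group; the first is the usual course of lithium amidates (an O-acyl isoimide would in any case rearrange by 1,3-acyl shift), and the second should follow because the planar imide holds the enolate carbon in the nodal plane of the enoyl π system.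

**Compound list**

1 | decanal | CCCCCCCCCC=O | starting material
2 | malonic acid | OC(=O)CC(=O)O | starting material
3 | 2-decylidenemalonic acid | CCCCCCCCCC=C(C(=O)O)C(=O)O | intermediate
4 | (2E)-dodec-2-enoic acid | CCCCCCCCC/C=C/C(=O)O | intermediate
5 | D-leucine methyl ester hydrochloride, methyl (2R)-2-amino-4-methylpentanoate hydrochloride | COC(=O)[C@H](N)CC(C)C.Cl | starting material
6 | O-[(2E)-dodec-2-enoyl]-N-[3-(dimethylamino)propyl]-N'-ethylisourea | CCCCCCCCC/C=C/C(=O)OC(NCC)=NCCCN(C)C | intermediate
7 | 1H-benzotriazol-1-yl (2E)-dodec-2-enoate | CCCCCCCCC/C=C/C(=O)On1nnc2ccccc12 | intermediate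
8 | methyl (2R)-2-[(2E)-dodec-2-enoylamino]-4-methylpentanoate | CCCCCCCCC/C=C/C(=O)N[C@H](CC(C)C)C(=O)OC | intermediate
9 | diketene, 4-methylideneoxetan-2-one | C=C1CC(=O)O1 | starting material
10 | lithium amidate of 8 | CCCCCCCCC/C=C/C(=O)[N-][C@H](CC(C)C)C(=O)OC.[Li+] | intermediate
11 | lithium (Z)-enolate of methyl (2R)-2-{[(2E)-dodec-2-enoyl](3-oxobutanoyl)amino}-4-methylpentanoate | CCCCCCCCC/C=C/C(=O)N(C(=O)/C=C(/C)[O-])[C@H](CC(C)C)C(=O)OC.[Li+] | intermediate
12 | lithium (5R)-3-acetyl-1-[(2E)-dodec-2-enoyl]-5-(2-methylpropyl)-2-oxo-1,5-dihydro-2H-pyrrol-4-olate | CCCCCCCCC/C=C/C(=O)N1C(=O)C(C(C)=O)=C([O-])[C@H]1CC(C)C.[Li+] | intermediate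
13 | reutericyclin C, (5R)-3-acetyl-1-[(2E)-dodec-2-enoyl]-4-hydroxy-5-(2-methylpropyl)-1,5-dihydro-2H-pyrrol-2-one | CCCCCCCCC/C=C/C(=O)N1C(=O)C(C(C)=O)=C(O)[C@H]1CC(C)C | target

**Summary**

Total step count: 3
Longest linear sequence: 3 steps (1 → 4 → 8 → 13)

**Steps most likely to fail**

First, step 3. The hindered amidate may be acylated slowly or at oxygen, the imide enolate may be diverted into 6-endo conjugate addition onto the enoyl group, or the configuration at C5 may erode if proton transfer between anionic intermediates is slow. The fallback uses known chemistry and changes the order of events, so that the ring is closed on a secondary amide that carries no enoyl group. It sets out from 5: N-acetoacetylation with diketene 9 and Et3N in CH2Cl2 at 0 °C should give methyl (2R)-4-methyl-2-(3-oxobutanoylamino)pentanoate F1. Lacey–Dieckmann cyclization with one equivalent of NaOMe in MeOH at rt for a short time should give sodium (5R)-3-acetyl-5-(2-methylpropyl)-2-oxo-1,5-dihydro-2H-pyrrol-4-olate F2, which is acidified with HCl to (5R)-3-acetyl-4-hydroxy-5-(2-methylpropyl)-1,5-dihydro-2H-pyrrol-2-one F3. In parallel, acid 4 is converted with oxalyl chloride and catalytic DMF in CH2Cl2 into (2E)-dodec-2-enoyl chloride F4. Double deprotonation of F3 with n-BuLi (2 equiv) in THF at −78 °C gives the dilithium salt of the tetramic acid F5, whose nitrogen anion should be acylated by F4. The fallback comes back to the route at the lithium tetramate 12 and, after acidification, at 13.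

Second, step 1. During the pyridine-mediated decarboxylation the double bond may migrate to the β,γ-position, or the E selectivity may be incomplete. The fallback sets out from 1: Horner–Wadsworth–Emmons olefination with triethyl phosphonoacetate (NaH, THF, 0 °C) should give ethyl (2E)-dodec-2-enoate F6. Saponification with LiOH in aqueous THF gives lithium (2E)-dodec-2-enoate F7, and acidification with HCl returns to the route at 4.

Third, step 2. The activated acid may rearrange to an unreactive N-acylurea, or the amine may add in conjugate fashion to the activated enoate, which would lower conversion. The fallback forms the alkene after the amide bond, so no activated enoate meets the amine. It sets out from 5: coupling with diethylphosphonoacetic acid (EDC·HCl, HOBt, N-methylmorpholine, CH2Cl2) should give methyl (2R)-2-[2-(diethoxyphosphoryl)acetylamino]-4-methylpentanoate F8. Horner–Wadsworth–Emmons olefination of F8 with decanal 1 under Masamune–Roush conditions (LiCl, DBU, MeCN, rt) should give the E-enamide and comes back to the route at 8.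

**Further compounds**

F1 | step 3 | methyl (2R)-4-methyl-2-(3-oxobutanoylamino)pentanoate | CC(=O)CC(=O)N[C@H](CC(C)C)C(=O)OC
F2 | step 3 | sodium (5R)-3-acetyl-5-(2-methylpropyl)-2-oxo-1,5-dihydro-2H-pyrrol-4-olate | O=C1N[C@H](CC(C)C)C([O-])=C1C(C)=O.[Na+]
F3 | step 3 | (5R)-3-acetyl-4-hydroxy-5-(2-methylpropyl)-1,5-dihydro-2H-pyrrol-2-one | O=C1N[C@H](CC(C)C)C(O)=C1C(C)=O
F4 | step 3 | (2E)-dodec-2-enoyl chloride | CCCCCCCCC/C=C/C(=O)Cl
F5 | step 3 | dilithium salt of (5R)-3-acetyl-4-hydroxy-5-(2-methylpropyl)-1,5-dihydro-2H-pyrrol-2-one | O=C1[N-][C@H](CC(C)C)C([O-])=C1C(C)=O.[Li+].[Li+]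
F6 | step 1 | ethyl (2E)-dodec-2-enoate | CCCCCCCCC/C=C/C(=O)OCC
F7 | step 1 | lithium (2E)-dodec-2-enoate | CCCCCCCCC/C=C/C(=O)[O-].[Li+]
F8 | step 2 | methyl (2R)-2-[2-(diethoxyphosphoryl)acetylamino]-4-methylpentanoate | CCOP(=O)(OCC)CC(=O)N[C@H](CC(C)C)C(=O)OC
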